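**Plan**

- Numbering: ring A = C1–C5, C10 (AcO at C1 and C2, Me2 at C4, C20 on C10); ring B = oxepane C5–C6(lactol)–O–C7–C8–C9–C10; ring C = C8, C9, C11–C14; ring D = C8, C13–C16 (C15=O, C17 on C16).
- Enabling feature: C7 is the only oxidised carbon on quaternary C8 and lies gamma to the C15 oxygen of ring D, so an exo C15 alcohol can be tied to a plain C8 methyl through a five-membered O–Si–C7 ring; C7 is therefore carried as CH3 and oxidised late.
- Retrosynthetic cuts, in order: the C9/C11 epoxide, C16–C17, the C6–O7 lactol bond (ring B), C7–O (C–H silylation), C1–O and C2–O, then C9=C11 and C9–C10, which separates a ring-A allyl unit from a ring C/D bicyclo[3.2.1]octanone.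
- Forward: ring C by Michael addition/aldol condensation, ring D by reductive aldol closure (C8–C15); ring-A chirality by a [2,3]-Wittig–Still shift; the halves are joined at C9–C10 by allylzinc addition and dehydrated; ring-A cis-hydroxylation; oxasilolane closure; ring B closes as the lactol; epoxidation ends the route.
- Stereochemistry: C13 from the prolinol-ether Michael step (C8 follows from the bridged closure, C15 is inverted to exo); C5 from a CBS reduction relayed by the [2,3] shift; C10 by allyl attack anti to C6; C1/C2 by Woodward hydroxylation on the C20 face; C16 by exo-face hydrogenation; C9/C11 by exo-face epoxidation; C6 equilibrates.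

Key step: step 22

Remark 1: β denotes the face of ring A that carries C20, α the opposite face; on the bicycle, exo is the side of the one-carbon bridge C14 and endo the side of the facing larger bridge.
Remark 2: only an exo C15–O (cis to C7 across ring D, O–C15–C8–C7 about 45°) can close an oxasilolane onto C7; for the endo epimer this angle is close to 80°, so C15 is set exo early and kept.
Remark 3: the lactol carbon C6 epimerises through the open hydroxy aldehyde; the anomer of the target is assumed to be the thermodynamically preferred one.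
Remark 4: compounds 7 and 8 are used as mixtures of epimers at the carbinol/chloride carbon, because both give the same allylzinc species.

**Ring A (steps 1–7)**

Step 1
Reactants: 1 2,4,4-trimethylcyclohex-2-en-1-one
Product: 2 (1S)-2,4,4-trimethylcyclohex-2-en-1-ol
Conditions: (R)-2-methyl-CBS-oxazaborolidine (10 mol%), BH3·SMe2, THF, −20 °C; MeOH, H2O
Reagents that add atoms: none
Why: Corey–Bakshi–Shibata reduction: within the catalyst–borane–ketone complex hydride is delivered to the carbonyl face that keeps the larger α-methylalkenyl arm away from the B-methyl group, which with the (R)-catalyst should give the (S)-carbinol that later fixes C5.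

Step 2
Reactants: 2 (1S)-2,4,4-trimethylcyclohex-2-en-1-ol
Product: 3 tributyl({[(1S)-2,4,4-trimethylcyclohex-2-en-1-yl]oxy}methyl)stannane
Conditions: KH, THF, 0 °C; Bu3SnCH2I, 25 °C
Reagents that add atoms: tributyl(iodomethyl)stannane, CCCC[Sn](CCCC)(CCCC)CI
Why: Williamson ether synthesis of the potassium alkoxide at the primary iodide; the carbinol centre is not involved.

Step 3
Reactants: 3 stannylmethyl ether
Product: 4 [(1R)-2,6,6-trimethylcyclohex-2-en-1-yl]methanol
Conditions: n-BuLi, THF, −78 °C; H2O
Reagents that add atoms: none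
Why: [2,3]-Wittig–Still rearrangement: tin–lithium exchange gives the α-alkoxy carbanion, which shifts suprafacially over the allyl unit, so the C5–C6 bond forms on the face that the C–O bond leaves, the carbinol chirality is relayed to C5 (R) and the alkene moves to C1=C10.

Step 4
Reactants: 4 [(1R)-2,6,6-trimethylcyclohex-2-en-1-yl]methanol
Product: 5 tert-butyl(diphenyl){[(1R)-2,6,6-trimethylcyclohex-2-en-1-yl]methoxy}silane
Conditions: TBDPSCl, imidazole, DMF, 25 °C
Reagents that add atoms: tert-butyl(chloro)diphenylsilane, CC(C)(C)[Si](Cl)(c1ccccc1)c1ccccc1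
Why: Imidazole-promoted silylation of the unhindered primary alcohol gives a silyl ether that should tolerate the later oxidising, organozinc and acidic steps.

Step 5
Reactants: 5 silyl ether
Product: 6 (4R)-4-({[tert-butyl(diphenyl)silyl]oxy}methyl)-3,5,5-trimethylcyclohex-2-en-1-one
Conditions: Rh2(cap)4 (1 mol%, cap = caprolactamate), t-BuOOH, NaHCO3, CH2Cl2, 25 °C
Reagents that add atoms: tert-butyl hydroperoxide, CC(C)(C)OO
Why: Dirhodium caprolactamate-catalysed allylic oxidation (tert-butylperoxyl radical chain) converts the ring allylic methylene C2 into the enone carbonyl in preference to the methyl group and the hindered tertiary C5–H, and bicarbonate is too weak a base to epimerise C5.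

Step 6
Reactants: 6 enone
Product: 7 (4R)-4-({[tert-butyl(diphenyl)silyl]oxy}methyl)-3,5,5-trimethylcyclohex-2-en-1-ol (both C1 epimers)
Conditions: NaBH4, CeCl3·7H2O, MeOH, −40 °C
Reagents that add atoms: none
Why: Luche reduction delivers hydride 1,2 to the enone; the new carbinol centre is inconsequential because both epimers give the same allylzinc species.

Step 7
Reactants: 7 allylic alcohol
Product: 8 tert-butyl{[(1R)-4-chloro-2,6,6-trimethylcyclohex-2-en-1-yl]methoxy}diphenylsilane (both C4 epimers)
Conditions: MsCl, 2,4,6-collidine, LiCl, DMF, 0 °C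
Reagents that add atoms: lithium chloride, [Li+].[Cl-]
Why: Mesylation followed by chloride displacement (SN2 or SN2') gives the allylic chloride; regio- and stereoisomers are equivalent precursors of one allylmetal.

**Ring C/D ketone (steps 8–14)**

Step 8
Reactants: 9 pent-4-enal; 10 pent-1-en-3-one
Product: 11 (2S)-5-oxo-2-(prop-2-en-1-yl)heptanal
Conditions: (S)-2-[diphenyl(trimethylsilyloxy)methyl]pyrrolidine (5 mol%), ethyl 3,4-dihydroxybenzoate (20 mol%), neat, 4 °C
Reagents that add atoms: none
Why: Enamine-catalysed Michael addition: the (E)-enamine of 9 is shielded on one face by the diphenyl(silyloxy)methyl group, so the enone adds to the open face and sets C13 (2S in 11).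

Step 9
Reactants: 11 keto aldehyde
Product: 12 (4S)-2-methyl-4-(prop-2-en-1-yl)cyclohex-2-en-1-one
Conditions: TsOH·H2O (10 mol%), toluene, 80 °C
Reagents that add atoms: none
Why: Acid-catalysed intramolecular aldol condensation (the ring-closing half of a Robinson annulation) joins C8 to the aldehyde carbon C14 and dehydrates to the enone, closing ring C under conditions not basic enough to racemise C13.

Step 10
Reactants: 12 allyl enone
Product: 13 [(1S)-3-methyl-4-oxocyclohex-2-en-1-yl]acetaldehyde
Conditions: OsO4 (2 mol%), NaIO4, 2,6-lutidine, dioxane/H2O, 25 °C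
Reagents that add atoms: sodium periodate, [Na+].[O-]I(=O)(=O)=O; osmium tetroxide (catalytic oxygen carrier), O=[Os](=O)(=O)=O
Why: Lemieux–Johnson oxidation: OsO4 dihydroxylates the electron-rich monosubstituted alkene much faster than the conjugated trisubstituted one and periodate cleaves the diol to the aldehyde.

Step 11
Reactants: 13 enone aldehyde
Product: 14 (1S,5R,7R)-7-hydroxy-1-methylbicyclo[3.2.1]octan-2-one (C15 hydroxyl endo)
Conditions: [(Ph3P)CuH]6 (0.2 equiv of hexamer), toluene, −40 to 0 °C; aq NH4Cl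
Reagents that add atoms: none
Why: Copper hydride reductive aldol cyclisation: conjugate hydride delivery to C14 gives the C8 copper enolate regiospecifically, which adds to the tethered aldehyde in a 5-exo aldol closure of ring D; the side chain on C13 can reach only one face of the enolate, which fixes C8, and a chelated chair-like closed transition state should place the C15 hydroxyl endo (any exo epimer formed is 16 and is carried on directly).

Step 12
Reactants: 14 endo ketol
Product: 15 (1S,5R,7S)-7-(chloroacetoxy)-1-methylbicyclo[3.2.1]octan-2-one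
Conditions: ClCH2CO2H, PPh3, DIAD, toluene, 0 to 25 °C
Reagents that add atoms: chloroacetic acid, OC(=O)CCl
Why: Mitsunobu reaction: chloroacetate displaces the alkoxyphosphonium group by SN2 from the open exo face, inverting C15 to the exo ester without base that could trigger retro-aldol cleavage.

Step 13
Reactants: 15 exo chloroacetate
Product: 16 (1S,5R,7S)-7-hydroxy-1-methylbicyclo[3.2.1]octan-2-one (C15 hydroxyl exo)
Conditions: thiourea, 2,6-lutidine, EtOH, 40 °C
Reagents that add atoms: none
Why: Thiourea dechloroacetylation (S-alkylation, then cyclisation to the thiazolidinone expels the alcohol) works near neutrality, so the β-hydroxy ketone is not exposed to retro-aldol conditions.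

Step 14
Reactants: 16 exo ketol
Product: 17 (1S,5R,7S)-7-{[tert-butyl(dimethyl)silyl]oxy}-1-methylbicyclo[3.2.1]octan-2-one
Conditions: TBSOTf, 2,6-lutidine, CH2Cl2, −78 °C
Reagents that add atoms: tert-butyldimethylsilyl trifluoromethanesulfonate, CC(C)(C)[Si](C)(C)OS(=O)(=O)C(F)(F)F
Why: Silyl triflate/lutidine silylation protects the hindered secondary alcohol at low temperature, and the silyl ether also blocks retro-aldol cleavage.

**Union and ring-A oxidation (steps 15–21)**

Step 15
Reactants: 8 allylic chloride; 17 silyloxy ketone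
Product: 19 C9 carbinol (ring A joined through C10 to C9 of the bicycle; C20 cis to C6; C9 hydroxyl endo), via allylzinc chloride 18 (not isolated)
Conditions: 8 (1.5 equiv), Zn dust, LiCl, THF, 25 °C; then 17, −78 to 0 °C; aq NH4Cl
Reagents that add atoms: none
Why: Allylic zinc addition to a ketone: zinc inserts into the allylic chloride in the presence of LiCl and the allylzinc adds through a six-membered cyclic transition state with allylic transposition (SE2'), a reaction type known to join a quaternary carbon to a tertiary carbinol carbon; the C9–C10 bond forms at the methyl-bearing terminus on the face anti to the C5 silyloxymethyl group (C20 cis to C6) and on the exo face of the ketone, and the C9 configuration is removed in the next step.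

Step 16
Reactants: 19 C9 carbinol
Product: 20 1,9(11)-diene (C1=C2 in ring A, C9=C11 in ring C)
Conditions: methyl N-(triethylammoniosulfonyl)carbamate, toluene, 60 °C
Reagents that add atoms: none
Why: Burgess dehydration (syn-elimination of the tertiary alcohol through its sulfamate ester); C11 is the only β-carbon that bears hydrogen, so the 9(11)-alkene is the only possible regioisomer.

Step 17
Reactants: 20 1,9(11)-diene
Product: 23 1β,2β-diacetate (C6 silyl ether and C15 silyl ether kept; 9(11)-ene kept), via iodo acetate 21 (not isolated), via hydroxy acetate 22 (not isolated)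
Conditions: I2, AgOAc, AcOH, 25 °C; then H2O, 45 °C; then Ac2O, pyridine, DMAP, 25 °C
Reagents that add atoms: silver acetate, CC(=O)[O-].[Ag+]; water, O; acetic anhydride, CC(=O)OC(C)=O
Why: Woodward cis-hydroxylation then acetylation: iodonium forms reversibly on the α face of C1=C2 (anti to the axial C20 and C4 methyl groups), acetate opens it trans-diaxially at C2 as in 4,4-dimethyl Δ2-steroids, the neighbouring acetate displaces the silver-activated iodide at C1 to a β-acetoxonium ion that water opens to the cis β-hydroxy acetate, and acetylation gives the 1β,2β-diacetate, while the 9(11)-alkene, which cannot complete an anti addition between two quaternary carbons, should be left.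

Step 18
Reactants: 23 diacetate bis-silyl ether
Product: 24 1β,2β-diacetoxy-9(11)-ene-6,15-diol (C15 hydroxyl exo)
Conditions: HF·pyridine, pyridine, THF, 0 to 25 °C
Reagents that add atoms: none
Why: Fluoride cleaves both silyl ethers (Si–F bond formation) while pyridine buffering leaves the two acetates in place.

Step 19
Reactants: 24 6,15-diol
Product: 25 C6 aldehyde with free exo C15 hydroxyl
Conditions: TEMPO (10 mol%), PhI(OAc)2, CH2Cl2, 25 °C
Reagents that add atoms: none
Why: Oxoammonium (TEMPO) oxidation with PhI(OAc)2 as terminal oxidant is selective for the primary alcohol, leaving the hindered secondary C15 hydroxyl, and C5 keeps its equatorial substituent.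

Step 20
Reactants: 25 hydroxy aldehyde
Product: 26 C6 dimethyl acetal with free exo C15 hydroxyl
Conditions: HC(OMe)3, PPTS (cat.), MeOH, 25 °C
Reagents that add atoms: trimethyl orthoformate, COC(OC)OC; methanol, CO
Why: Acid-catalysed acetalisation; in methanol the acyclic dimethyl acetal is favoured over a seven-membered cyclic acetal with the C15 hydroxyl, which therefore stays free.

Step 21
Reactants: 26 acetal alcohol
Product: 27 C15 exo diethyl(hydrido)silyl ether (C8 methyl, 9(11)-ene, C6 dimethyl acetal, 1β,2β-diacetate)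
Conditions: Et2SiHCl, Et3N, DMAP (cat.), CH2Cl2, 0 °C
Reagents that add atoms: chlorodiethylsilane, CC[SiH](Cl)CC
Why: Base-mediated silylation of the alcohol with the small chlorohydrosilane gives the (hydrido)silyl ether needed as the tether.

**Key step and endgame (steps 22–29)**

Step 22
Reactants: 27 C15 diethyl(hydrido)silyl ether
Product: 28 oxasilolane (C7–SiEt2–O–C15, cis-fused to ring D)
Conditions: [Ir(cod)OMe]2 (2 mol%), 3,4,7,8-tetramethyl-1,10-phenanthroline (5 mol%), norbornene (1.5 equiv), THF, 100 °C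
Reagents that add atoms: none
Why: The Si–H bond adds oxidatively to the phenanthroline-ligated iridium centre, the tethered metal cleaves a C–H bond of the C8 methyl group (C7) within a five-membered O–Si–Ir–C arrangement, and C–Si reductive elimination releases the oxasilolane while the two hydrogen atoms are passed to norbornene. The closest known reaction type is the iridium-catalysed, hydroxyl-directed dehydrogenative silylation of primary γ-C–H bonds in (hydrido)silyl ethers, whose products are oxidised to 1,3-diols. The one ring formed, the oxasilolane (Si, O, C15, C8, C7), closes by C7–Si bond formation in a five-membered mode and is cis-fused to ring D. No stereocentre is created, and C15 and C8 are untouched. The step needs selectivity for the primary C7–H over the secondary C14/C16 and tertiary C13 hydrogens and over the alkene: the exo C15–O holds silicon about 45° from the C8–C7 bond so that only C7 can complete a five-membered ring (C14 and C13 would give bridged rings across ring D), C16 carries no methyl group, and the 9(11)-alkene, buried between quaternary C8 and C10, should be a far poorer hydrogen acceptor than norbornene.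

Step 23
Reactants: 28 oxasilolane
Product: 29 7,15-diol (C7 primary, C15 exo secondary)
Conditions: H2O2 (30% aq), KHCO3, THF/MeOH, 40 °C
Reagents that add atoms: hydrogen peroxide, OO
Why: Tamao–Fleming oxidation: hydroperoxide adds to the alkoxysilane silicon, C7 migrates from silicon to oxygen and hydrolysis of the Si–O bonds releases the 1,3-diol; the bicarbonate-buffered medium should spare the hindered secondary acetates and the acetal.

Step 24
Reactants: 29 7,15-diol
Product: 30 C7 tert-butyldimethylsilyl ether with free C15 hydroxyl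
Conditions: TBSCl, imidazole, DMF, 0 °C
Reagents that add atoms: tert-butyl(chloro)dimethylsilane, CC(C)(C)[Si](C)(C)Cl
Why: Silylation with the chlorosilane and imidazole distinguishes the primary C7 hydroxyl from the hindered secondary C15 hydroxyl.

Step 25
Reactants: 30 C7 silyl ether alcohol
Product: 31 C15 ketone (C7 silyl ether)
Conditions: Dess–Martin periodinane, NaHCO3, CH2Cl2, 25 °C
Reagents that add atoms: none
Why: Dess–Martin oxidation of the secondary alcohol under buffered, non-basic conditions gives the ketone, and the β-silyloxy ketone cannot undergo retro-aldol loss of C7.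

Step 26
Reactants: 31 C15 ketone
Product: 34 16-methylene 15-ketone (C16=C17), via Mannich base 32 (not isolated), via ammonium iodide 33 (not isolated)
Conditions: LiHMDS, THF, −78 °C; CH2=NMe2+ I−, −78 to 0 °C; MeI, 25 °C; aq NaHCO3, CH2Cl2, 25 °C
Reagents that add atoms: N,N-dimethylmethyleneiminium iodide, C=[N+](C)C.[I-]
Why: Mannich α-methylenation: the ketone can enolise only towards C16 (C8 is quaternary) and should be deprotonated far faster than the acetates at −78 °C, the enolate adds to the iminium salt from the exo face, and N-methylation followed by mild base elimination (E1cB) gives the exocyclic enone.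

Step 27
Reactants: 34 exocyclic enone
Product: 35 16-endo-methyl 15-ketone
Conditions: H2 (1 atm), Pd/C (5% palladium on carbon), EtOAc, 25 °C
Reagents that add atoms: none
Why: Heterogeneous hydrogenation of the unhindered exocyclic enone: hydrogen should be delivered from the exo face (C14 side) of the two-carbon bridge, which places the new methyl group endo as required at C16, while the shielded trisubstituted 9(11)-alkene is left.

Step 28
Reactants: 35 methyl ketone
Product: 37 lactol 9(11)-ene (ring B closed), via hydroxy aldehyde 36 (not isolated)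
Conditions: HF (48% aq), MeCN, 0 °C
Reagents that add atoms: water, O
Why: Aqueous acid removes the silyl ether and hydrolyses the acetal; the liberated C7 hydroxyl adds to the C6 aldehyde (7-exo-trig hemiacetalisation) to close ring B as the lactol, whose anomeric centre equilibrates to the more stable configuration, and the short, cold exposure should avoid enolisation at C16.

Step 29
Reactants: 37 lactol 9(11)-ene
Product: 38 CNP0210140.1
Conditions: dimethyldioxirane, acetone/CH2Cl2, 0 °C
Reagents that add atoms: dimethyldioxirane, CC1(C)OO1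
Why: Dioxirane epoxidation of the trisubstituted alkene: oxygen should be transferred to the exo face (C14 side), the endo face being blocked by the C15/C16 bridge and its endo methyl group, and the neutral reagent spares the ketone (no Baeyer–Villiger reaction) and the lactol.

**Compound list**

1 | 2,4,4-trimethylcyclohex-2-en-1-one | CC1=CC(C)(C)CCC1=O | starting material
2 | (1S)-2,4,4-trimethylcyclohex-2-en-1-ol | CC1=CC(C)(C)CC[C@@H]1O | intermediate
3 | tributyl({[(1S)-2,4,4-trimethylcyclohex-2-en-1-yl]oxy}methyl)stannane | CC1=CC(C)(C)CC[C@@H]1OC[Sn](CCCC)(CCCC)CCCC | intermediate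
4 | [(1R)-2,6,6-trimethylcyclohex-2-en-1-yl]methanol | CC1=CCCC(C)(C)[C@H]1CO | intermediate
5 | tert-butyl(diphenyl){[(1R)-2,6,6-trimethylcyclohex-2-en-1-yl]methoxy}silane | CC1=CCCC(C)(C)[C@H]1CO[Si](c2ccccc2)(c3ccccc3)C(C)(C)C | intermediate
6 | (4R)-4-({[tert-butyl(diphenyl)silyl]oxy}methyl)-3,5,5-trimethylcyclohex-2-en-1-one | CC1=CC(=O)CC(C)(C)[C@H]1CO[Si](c2ccccc2)(c3ccccc3)C(C)(C)C | intermediate
7 | (4R)-4-({[tert-butyl(diphenyl)silyl]oxy}methyl)-3,5,5-trimethylcyclohex-2-en-1-ol, both C1 epimers | CC1=CC(O)CC(C)(C)[C@H]1CO[Si](c2ccccc2)(c3ccccc3)C(C)(C)C | intermediate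
8 | tert-butyl{[(1R)-4-chloro-2,6,6-trimethylcyclohex-2-en-1-yl]methoxy}diphenylsilane, both C4 epimers | CC1=CC(Cl)CC(C)(C)[C@H]1CO[Si](c2ccccc2)(c3ccccc3)C(C)(C)C | intermediate
9 | pent-4-enal | C=CCCC=O | starting material
10 | pent-1-en-3-one | CCC(=O)C=C | starting material
11 | (2S)-5-oxo-2-(prop-2-en-1-yl)heptanal | CCC(=O)CC[C@@H](CC=C)C=O | intermediate
12 | (4S)-2-methyl-4-(prop-2-en-1-yl)cyclohex-2-en-1-one | O=C1CC[C@@H](CC=C)C=C1C | intermediate
13 | [(1S)-3-methyl-4-oxocyclohex-2-en-1-yl]acetaldehyde | O=C1CC[C@@H](CC=O)C=C1C | intermediate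
14 | (1S,5R,7R)-7-hydroxy-1-methylbicyclo[3.2.1]octan-2-one (hydroxyl endo) | O=C1CC[C@@H]2C[C@@]1(C)[C@H](O)C2 | intermediate
15 | (1S,5R,7S)-7-(chloroacetoxy)-1-methylbicyclo[3.2.1]octan-2-one | O=C1CC[C@@H]2C[C@@]1(C)[C@@H](OC(=O)CCl)C2 | intermediate
16 | (1S,5R,7S)-7-hydroxy-1-methylbicyclo[3.2.1]octan-2-one (hydroxyl exo) | O=C1CC[C@@H]2C[C@@]1(C)[C@@H](O)C2 | intermediate
17 | (1S,5R,7S)-7-{[tert-butyl(dimethyl)silyl]oxy}-1-methylbicyclo[3.2.1]octan-2-one | O=C1CC[C@@H]2C[C@@]1(C)[C@@H](O[Si](C)(C)C(C)(C)C)C2 | intermediate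
18 | {(4R)-4-({[tert-butyl(diphenyl)silyl]oxy}methyl)-3,5,5-trimethylcyclohex-2-en-1-yl}zinc chloride (LiCl adduct, allylic isomers interconvert) | CC1=CC([Zn]Cl)CC(C)(C)[C@H]1CO[Si](c2ccccc2)(c3ccccc3)C(C)(C)C | intermediate (not isolated)
19 | C9 carbinol: ring A (C1=C2, C20 β, C6 silyl ether β) bonded through C10 to C9 of the bicycle (C9 hydroxyl endo, C15 silyl ether exo) | C1=CCC(C)(C)[C@@H](CO[Si](c2ccccc2)(c3ccccc3)C(C)(C)C)[C@]1(C)[C@]4(O)CC[C@@H]5C[C@@]4(C)[C@@H](O[Si](C)(C)C(C)(C)C)C5 | intermediate
20 | 1,9(11)-diene (6-O-TBDPS, 15-exo-O-TBS) | C1=CCC(C)(C)[C@@H](CO[Si](c2ccccc2)(c3ccccc3)C(C)(C)C)[C@]1(C)C4=CC[C@@H]5C[C@@]4(C)[C@@H](O[Si](C)(C)C(C)(C)C)C5 | intermediate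
21 | 1α-iodo-2β-acetate of 20 (trans-diaxial) | CC(=O)O[C@H]1CC(C)(C)[C@@H](CO[Si](c2ccccc2)(c3ccccc3)C(C)(C)C)[C@](C)(C4=CC[C@@H]5C[C@@]4(C)[C@@H](O[Si](C)(C)C(C)(C)C)C5)[C@@H]1I | intermediate (not isolated)
22 | 1β-hydroxy-2β-acetate | CC(=O)O[C@H]1CC(C)(C)[C@@H](CO[Si](c2ccccc2)(c3ccccc3)C(C)(C)C)[C@](C)(C4=CC[C@@H]5C[C@@]4(C)[C@@H](O[Si](C)(C)C(C)(C)C)C5)[C@H]1O | intermediate (not isolated)
23 | 1β,2β-diacetate (6-O-TBDPS, 15-exo-O-TBS, 9(11)-ene) | CC(=O)O[C@H]1CC(C)(C)[C@@H](CO[Si](c2ccccc2)(c3ccccc3)C(C)(C)C)[C@](C)(C4=CC[C@@H]5C[C@@]4(C)[C@@H](O[Si](C)(C)C(C)(C)C)C5)[C@H]1OC(C)=O | intermediate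
24 | 1β,2β-diacetoxy-9(11)-ene-6,15-diol (15-OH exo) | CC(=O)O[C@H]1CC(C)(C)[C@@H](CO)[C@](C)(C2=CC[C@@H]3C[C@@]2(C)[C@@H](O)C3)[C@H]1OC(C)=O | intermediate
25 | C6 aldehyde, 15-exo-ol | CC(=O)O[C@H]1CC(C)(C)[C@@H](C=O)[C@](C)(C2=CC[C@@H]3C[C@@]2(C)[C@@H](O)C3)[C@H]1OC(C)=O | intermediate
26 | C6 dimethyl acetal, 15-exo-ol | CC(=O)O[C@H]1CC(C)(C)[C@@H](C(OC)OC)[C@](C)(C2=CC[C@@H]3C[C@@]2(C)[C@@H](O)C3)[C@H]1OC(C)=O | intermediate
27 | C15 exo diethyl(hydrido)silyl ether of 26 | CC(=O)O[C@H]1CC(C)(C)[C@@H](C(OC)OC)[C@](C)(C2=CC[C@@H]3C[C@@]2(C)[C@@H](O[SiH](CC)CC)C3)[C@H]1OC(C)=O | intermediate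
28 | oxasilolane (C7–SiEt2–O–C15, cis-fused to ring D) | CC(=O)O[C@H]1CC(C)(C)[C@@H](C(OC)OC)[C@](C)(C2=CC[C@@H]3C[C@]24C[Si](CC)(CC)O[C@H]4C3)[C@H]1OC(C)=O | intermediate
29 | 7,15-diol (C6 dimethyl acetal) | CC(=O)O[C@H]1CC(C)(C)[C@@H](C(OC)OC)[C@](C)(C2=CC[C@@H]3C[C@@]2(CO)[C@@H](O)C3)[C@H]1OC(C)=O | intermediate
30 | 7-O-TBS ether, 15-exo-ol | CC(=O)O[C@H]1CC(C)(C)[C@@H](C(OC)OC)[C@](C)(C2=CC[C@@H]3C[C@@]2(CO[Si](C)(C)C(C)(C)C)[C@@H](O)C3)[C@H]1OC(C)=O | intermediate
31 | 7-O-TBS ether, 15-ketone | CC(=O)O[C@H]1CC(C)(C)[C@@H](C(OC)OC)[C@](C)(C2=CC[C@@H]3C[C@@]2(CO[Si](C)(C)C(C)(C)C)C(=O)C3)[C@H]1OC(C)=O | intermediate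
32 | 16-exo-(dimethylaminomethyl) 15-ketone | CC(=O)O[C@H]1CC(C)(C)[C@@H](C(OC)OC)[C@](C)(C2=CC[C@@H]3C[C@@]2(CO[Si](C)(C)C(C)(C)C)C(=O)[C@H]3CN(C)C)[C@H]1OC(C)=O | intermediate (not isolated)
33 | 16-exo-(trimethylammoniomethyl) 15-ketone iodide | CC(=O)O[C@H]1CC(C)(C)[C@@H](C(OC)OC)[C@](C)(C2=CC[C@@H]3C[C@@]2(CO[Si](C)(C)C(C)(C)C)C(=O)[C@H]3C[N+](C)(C)C)[C@H]1OC(C)=O.[I-] | intermediate (not isolated)
34 | 16-methylene 15-ketone | CC(=O)O[C@H]1CC(C)(C)[C@@H](C(OC)OC)[C@](C)(C2=CC[C@@H]3C[C@@]2(CO[Si](C)(C)C(C)(C)C)C(=O)C3=C)[C@H]1OC(C)=O | intermediate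
35 | 16-endo-methyl 15-ketone | CC(=O)O[C@H]1CC(C)(C)[C@@H](C(OC)OC)[C@](C)(C2=CC[C@@H]3C[C@@]2(CO[Si](C)(C)C(C)(C)C)C(=O)[C@@H]3C)[C@H]1OC(C)=O | intermediate
36 | 7-hydroxy 6-aldehyde (open form of 37) | CC(=O)O[C@H]1CC(C)(C)[C@@H](C=O)[C@](C)(C2=CC[C@@H]3C[C@@]2(CO)C(=O)[C@@H]3C)[C@H]1OC(C)=O | intermediate (not isolated)
37 | lactol 9(11)-ene (ring B closed) | CC(=O)O[C@H]1CC(C)(C)[C@H]2[C@H](O)OC[C@@]34C[C@@H](CC=C3[C@]2(C)[C@H]1OC(C)=O)[C@@H](C)C4=O | intermediate
38 | CNP0210140.1 (1β,2β-diacetoxy lactol, 9,11-exo-epoxide, 16-endo-methyl 15-ketone) | CC(=O)O[C@H]1CC(C)(C)[C@H]2[C@H](O)OC[C@@]34C[C@@H](C[C@H]5O[C@]53[C@]2(C)[C@H]1OC(C)=O)[C@@H](C)C4=O | target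

**Step count and risks**

Total step count: 29. Longest linear sequence: 22 steps (steps 8–14, then 15–29; the ring-A branch, steps 1–7, is of equal length).

Steps most likely to fail:

1. Step 15 (allylzinc union). The addition to the α-quaternary ketone may be slow and reversible, so that the zinc alkoxide reverts (retro-allylation) and the allyl unit re-adds through its less hindered terminus, or 17 is recovered.

2. Step 17 (Woodward hydroxylation). The iodonium/acetoxonium sequence may be diverted by attack on the 9(11)-alkene, by a 1,2-shift at the neopentylic C1 during silver-assisted ionisation, or by acetolysis of a silyl ether. The fallback hydroxylates the open face and then corrects both carbinol centres one after the other; it sets out from 20 and comes back at 23. OsO4/NMO should add only to the α face of C1=C2, giving the 1α,2α-diol F1. One equivalent of Dess–Martin periodinane should oxidise the unhindered equatorial C2 hydroxyl to the 2-keto-1α-ol F2, and DBU should equilibrate C1 to the equatorial 1β-hydroxy ketone F3. NaBH4 should attack C2 from the α face, away from the two syn-axial methyl groups, to give the 1β,2β-diol F4, and acetylation gives 23.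

3. Step 22 (C–H silylation). C–H cleavage at the bridgehead methyl, reached near the edge of the geometric range, may be outrun by loss of the hydrosilane (hydrogen transfer without ring closure, hydrosilylation or migration of the 9(11)-alkene). The fallback oxidises the same methyl group by nitrogen-directed palladium catalysis; it sets out from 26 and comes back at 31. Dess–Martin oxidation would give the methyl ketone F5, and MeONH2·HCl/pyridine the oxime ether F6 (OMe anti to C8). Pd(OAc)2 (10 mol%) with PhI(OAc)2 in 1,2-dichloroethane at 80 °C should acetoxylate the β-methyl group through a five-membered palladacycle to give the C7 acetate F7. Methanolysis catalysed by [Bu2Sn(Cl)OSn(OH)Bu2]2 should free only the primary alcohol, giving the hydroxy oxime F8; TBSCl/imidazole gives the silyl ether oxime F9, and TiCl3/NH4OAc in aqueous THF cleaves the oxime ether to 31.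

**Further compounds**

F1 | step 17 | 1α,2α-diol of 20 | O[C@@H]1CC(C)(C)[C@@H](CO[Si](c2ccccc2)(c3ccccc3)C(C)(C)C)[C@](C)(C4=CC[C@@H]5C[C@@]4(C)[C@@H](O[Si](C)(C)C(C)(C)C)C5)[C@@H]1O
F2 | step 17 | 2-keto-1α-ol | O=C1CC(C)(C)[C@@H](CO[Si](c2ccccc2)(c3ccccc3)C(C)(C)C)[C@](C)(C4=CC[C@@H]5C[C@@]4(C)[C@@H](O[Si](C)(C)C(C)(C)C)C5)[C@@H]1O
F3 | step 17 | 2-keto-1β-ol | O=C1CC(C)(C)[C@@H](CO[Si](c2ccccc2)(c3ccccc3)C(C)(C)C)[C@](C)(C4=CC[C@@H]5C[C@@]4(C)[C@@H](O[Si](C)(C)C(C)(C)C)C5)[C@H]1O
F4 | step 17 | 1β,2β-diol | O[C@H]1CC(C)(C)[C@@H](CO[Si](c2ccccc2)(c3ccccc3)C(C)(C)C)[C@](C)(C4=CC[C@@H]5C[C@@]4(C)[C@@H](O[Si](C)(C)C(C)(C)C)C5)[C@H]1O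
F5 | step 22 | 15-ketone with C8 methyl (from 26) | CC(=O)O[C@H]1CC(C)(C)[C@@H](C(OC)OC)[C@](C)(C2=CC[C@@H]3C[C@@]2(C)C(=O)C3)[C@H]1OC(C)=O
F6 | step 22 | 15-(O-methyl oxime) | CC(=O)O[C@H]1CC(C)(C)[C@@H](C(OC)OC)[C@](C)(C2=CC[C@@H]3C[C@@]2(C)C(=NOC)C3)[C@H]1OC(C)=O
F7 | step 22 | 7-acetoxy 15-(O-methyl oxime) | CC(=O)O[C@H]1CC(C)(C)[C@@H](C(OC)OC)[C@](C)(C2=CC[C@@H]3C[C@@]2(COC(C)=O)C(=NOC)C3)[C@H]1OC(C)=O
F8 | step 22 | 7-hydroxy 15-(O-methyl oxime) | CC(=O)O[C@H]1CC(C)(C)[C@@H](C(OC)OC)[C@](C)(C2=CC[C@@H]3C[C@@]2(CO)C(=NOC)C3)[C@H]1OC(C)=O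
F9 | step 22 | 7-O-TBS 15-(O-methyl oxime) | CC(=O)O[C@H]1CC(C)(C)[C@@H](C(OC)OC)[C@](C)(C2=CC[C@@H]3C[C@@]2(CO[Si](C)(C)C(C)(C)C)C(=NOC)C3)[C@H]1OC(C)=O
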